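| flask | substrate | remark | time |
|---|---|---|---|
| birch | 0.13 M | run made earlier |  |
| larch | 0.30 M | run made earlier |  |
| flask | 0.20 M |  | 2.0 d |

| run | time / h | substrate / % | side product / % | target / % |
|---|---|---|---|---|
| birch | 6.00 | 102 | 0 | 0 |
| birch | 12.0 | 97 | 2 | 5 |
| birch | 15.0 | 96 | 0 | 5 |
| birch | 20.0 | 98 | 0 | 4 |
| birch | 30.0 | 92 | 0 | 8 |
| birch | 40.0 | 92 | 3 | 9 |
| larch | 2.00 | 100 | 1 | 1 |
| larch | 6.00 | 99 | 1 | 0 |
| larch | 10.0 | 96 | 0 | 0 |
| larch | 15.0 | 95 | 0 | 1 |
| larch | 25.0 | 93 | 0 | 5 |
| larch | 30.0 | 92 | 1 | 7 |
| larch | 40.0 | 45 | 2 | 47 |

(standard deviation of a reading: 2 percentage points)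

- in percentages every species weighs as the substrate in it: one side product counts as two

- where most of what was charged as substrate, at 2.0 d is found (substrate / side product / target)
- the largest share itself, whichever of these holds it, in percent of the substrate charged

- The easy step is a straight line: the birch run falls to 92% of its substrate by 40.0 h, and I replace that curve by its mean, the fraction of the charge lost per hour, which I call the background rate (an initial rate). It is 0.00200 h⁻¹, read with the scatter of the readings.
- The larch run does not stay there. In the larch run, between 30.0 h and 40.0 h, substrate goes at 0.0470 h⁻¹, which is 23.5 times the background rate, while target climbs from 7% to 47%.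
- My reckoning for the flask: at the background rate it loses 9.60% in 2.0 d, leaving 90.4% as substrate. Substrate holds the largest share, and this figure errs high once a speed-up begins in the flask.
- The forecast also says substrate, but at 70%, lower than mine, adding that “the takeoff timing is very uncertain”.
- The flask gives substrate at 82.7%, with target at 14.1% and side product at 3.19%.

    substrate + 2 target → 3 target (k = 15.0 L² mol⁻² h⁻¹)
    substrate → target (k = 0.00150 h⁻¹)
    substrate + target → side product (k = 0.0390 L mol⁻¹ h⁻¹)

- The flask's mean rate is 0.00360 h⁻¹, 1.80 times the background rate, so my straight line stands 7.7 percentage points too high. The flask still holds 82.7% as substrate because the reading comes at 2.0 d and not ten times later, and in part because of the step of substrate and target into side product: with that step taken away the flask holds 77.3%, and at 20.0 d it holds 0%. Read earlier, at 20 h, the same charge is still on the line: the background rate gives 96.0%, and that neighbour flask holds 96.5%.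

The readings were computed with made-up constants.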